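Everything rests on cutting ring A of flavone 1, the unit joined through C8. Its oxygenated carbons C5 and C7 are 1,3-related like the two carbonyls of a malonate, and C8–C8a–C4a is a three-carbon nucleophile once ring C exists as a 4-pyranone. Because O1 then sits on C8a before ring A is made, the benzylic carbon on C8a must become C8; a 6-aryl isomer cannot arise. One operation joins C7–C8 and C4a–C5 and delivers ring A as the free 5,7-diol. The precursor is 2-(2-bromo-5-methoxybenzyl)-6-(4-methoxyphenyl)-4-pyranone, made from a 1,3,5-triketone; its bromide later carries flavone 2 through one carbonylative annulation.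

Key step: step 4

Assumption: the SMILES gives no descriptor for the hindered C8–aryl axis, so the axis is made without control (racemic if it proves configurationally stable). The target has no stereocentre.
Remark: locants O1 to C8a and rings A and C refer to flavone 1. Flavone 2 is the chromenone bonded through its C2 to the same anisole ring.
Remark: bromine is kept as the only handle on the benzyl ring. An ortho ester, nitrile or alkyne would offer C4a a rival six-membered closure in step 4.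
Remark: compounds 1, 4, 8 and 16 are treated as purchasable.

Step 1
Reactants: 1 2-(2-bromo-5-methoxyphenyl)acetic acid
Product: 3 2-(2-bromo-5-methoxyphenyl)-N-methoxy-N-methylacetamide, via acyl imidazolide 2 (not isolated)
Conditions: CDI (1.1 equiv), CH2Cl2, 23 °C; then MeNH(OMe)·HCl (1.3 equiv), 23 °C
Reagents that add atoms: N,O-dimethylhydroxylamine hydrochloride, Cl.CNOC; 1,1'-carbonyldiimidazole, O=C(n1ccnc1)n1ccnc1 (supplies the imidazolyl group of 2 only)
Why: Standard Weinreb amide formation through an acyl imidazolide; the amide is preferred to an ester because its benzylic CH2 is less acidic and it releases no ketone before the quench of the next step.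

Step 2
Reactants: 3 2-(2-bromo-5-methoxyphenyl)-N-methoxy-N-methylacetamide; 4 1-(4-methoxyphenyl)butane-1,3-dione
Product: 6 1-(2-bromo-5-methoxyphenyl)-6-(4-methoxyphenyl)hexane-2,4,6-trione, via dilithium dianion 5 (not isolated)
Conditions: 4 (1.5 equiv), LiN(iPr)2 (3.1 equiv), THF, −78 → 0 °C; 3 (1.0 equiv), −78 → −20 °C; 1 M HCl
Reagents that add atoms: none
Why: Claisen-type acylation of a β-diketone dianion at its terminal carbon, the more basic and only reactive site, by a Weinreb amide is a known route to 1,3,5-tricarbonyl compounds, and the aryl bromide is inert because no free amide base remains.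

Step 3
Reactants: 6 1-(2-bromo-5-methoxyphenyl)-6-(4-methoxyphenyl)hexane-2,4,6-trione
Product: 7 2-(2-bromo-5-methoxybenzyl)-6-(4-methoxyphenyl)-4H-pyran-4-one
Conditions: p-TsOH·H2O (0.2 equiv), toluene, reflux, Dean–Stark
Reagents that add atoms: none
Why: Acid-catalysed cyclodehydration of a 1,3,5-triketone is the classical 4-pyranone synthesis and can give one pyranone only, since oxygen can bridge only the two outer carbonyl carbons.

Step 4
Reactants: 7 2-(2-bromo-5-methoxybenzyl)-6-(4-methoxyphenyl)-4H-pyran-4-one; 8 bis(2,4,6-trichlorophenyl) malonate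
Product: 14 8-(2-bromo-5-methoxyphenyl)-5,7-dihydroxy-2-(4-methoxyphenyl)-4H-chromen-4-one, via lithium dienolate 9 (not isolated), via lithium malonate enolate 10 (not isolated), via aryloxycarbonylketene 11 (not isolated), via keto ester 12 (not isolated), via dienylketene 13 (not isolated)
Conditions: 7 + 8 (1.2 equiv), THF, −78 °C; LiN(SiMe3)2 (2.2 equiv) dropwise; −78 → 23 °C, then 60 °C; 1 M HCl
Reagents that add atoms: none
Why: Proposed new method: the CH2 of 8 is far more acidic than the benzylic CH2 of 7, so a dienolate alone would merely be protonated; both partners are therefore deprotonated at −78 °C (9 and 10), and on warming 10 expels trichlorophenoxide (E1cB) to ketene 11, an acyl donor without acidic hydrogen that 9 captures at its γ-carbon to form C7–C8 (enolate of 12). A second E1cB loss of aryloxide, with enolisation of C7 towards C8, gives dienylketene 13 (C4a=C8a–C8=C7–C6=C5=O), which closes ring A by 6π electrocyclisation between C4a and C5, the pericyclic equivalent of a 6-(enolexo)-exo-trig Dieckmann acylation, and tautomerisation to the resorcinol makes the sequence irreversible. The closest known reaction types are γ-deprotonation and acylation of 2-alkyl-4-pyranones, cyclocondensation of bis(2,4,6-trichlorophenyl) malonates with 1,3-dinucleophiles, the Effenberger annulation of enol ethers with malonyl dichloride, and the dienylketene closure that ends a Danheiser benzannulation. No stereocentre is created, since C8 of 12 is labile and becomes sp2. The step needs C- rather than O-acylation and attack through C8 and C4a only: 7 has γ-hydrogens on one flank alone, an O-acylated dienolate is itself an acyl donor and re-enters the manifold, 12 has no five- to seven-membered O-closure open to it, and because the malonyl unit is symmetrical either order of the two C-acylations ends at 14. The aryl bromide, the methyl ethers and the pyranone ring should tolerate LiN(SiMe3)2 up to 60 °C, and 14 should emerge with both hydroxyls free.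

Step 5
Reactants: 14 8-(2-bromo-5-methoxyphenyl)-5,7-dihydroxy-2-(4-methoxyphenyl)-4H-chromen-4-one
Product: 15 5,7-bis(benzyloxy)-8-(2-bromo-5-methoxyphenyl)-2-(4-methoxyphenyl)-4H-chromen-4-one
Conditions: BnBr (3 equiv), K2CO3 (4 equiv), DMF, 70 °C
Reagents that add atoms: benzyl bromide, BrCc1ccccc1
Why: Williamson ether synthesis, in which the acidic 7-OH reacts first and excess bromide at 70 °C also alkylates the hydrogen-bonded 5-OH, so that no phenol of flavone 1 can intercept the acylpalladium species of step 6 and all four protecting groups fall together in step 7.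

Step 6
Reactants: 15 5,7-bis(benzyloxy)-8-(2-bromo-5-methoxyphenyl)-2-(4-methoxyphenyl)-4H-chromen-4-one; 16 1-[2,4-bis(benzyloxy)-6-hydroxyphenyl]ethan-1-one
Product: 19 5,7-bis(benzyloxy)-8-{2-[5,7-bis(benzyloxy)-4-oxo-4H-chromen-2-yl]-5-methoxyphenyl}-2-(4-methoxyphenyl)-4H-chromen-4-one, via aryl ester 17 (not isolated), via 1,3-diketone 18 (not isolated)
Conditions: 16 (1.3 equiv), Pd(OAc)2 (5 mol %), dppb (7.5 mol %), DBU (3 equiv), CO (10 bar), DMSO, 120 °C
Reagents that add atoms: carbon monoxide, [C-]#[O+]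
Why: This is the known palladium-catalysed carbonylative coupling of aryl bromides with 2-hydroxyacetophenones to flavones, in which oxidative addition, CO insertion and capture by the phenoxide give 17, DBU drives the Baker–Venkataraman acyl shift to 18 and cyclodehydration closes ring C of flavone 2, while the substituted C7 and C8a leave the acylpalladium no C–H bond for a fluorenone-type closure.

Step 7
Reactants: 19 5,7-bis(benzyloxy)-8-{2-[5,7-bis(benzyloxy)-4-oxo-4H-chromen-2-yl]-5-methoxyphenyl}-2-(4-methoxyphenyl)-4H-chromen-4-one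
Product: 20 8-[2-(5,7-dihydroxy-4-oxo-4H-chromen-2-yl)-5-methoxyphenyl]-5,7-dihydroxy-2-(4-methoxyphenyl)-4H-chromen-4-one (target)
Conditions: H2 (1 atm), 10% Pd/C, THF–MeOH, 23 °C
Reagents that add atoms: none
Why: Catalytic hydrogenolysis cleaves the four aryl benzyl ethers, whereas the aryl methyl ethers are inert and the C2=C3 bonds of both flavones, being aryl-conjugated vinylogous esters, should resist reduction at ambient pressure and temperature.

Compound list
1 | 2-(2-bromo-5-methoxyphenyl)acetic acid | COc1ccc(Br)c(CC(=O)O)c1 | starting material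
2 | 2-(2-bromo-5-methoxyphenyl)-1-(1H-imidazol-1-yl)ethan-1-one | COc1ccc(Br)c(CC(=O)n2ccnc2)c1 | intermediate
3 | 2-(2-bromo-5-methoxyphenyl)-N-methoxy-N-methylacetamide | COc1ccc(Br)c(CC(=O)N(C)OC)c1 | intermediate
4 | 1-(4-methoxyphenyl)butane-1,3-dione | COc1ccc(C(=O)CC(C)=O)cc1 | starting material
5 | dilithium (Z)-1-(4-methoxyphenyl)buta-1,3-diene-1,3-diolate | [Li+].[Li+].COc1ccc(/C([O-])=C/C(=C)[O-])cc1 | intermediate
6 | 1-(2-bromo-5-methoxyphenyl)-6-(4-methoxyphenyl)hexane-2,4,6-trione (drawn as the triketo tautomer) | COc1ccc(C(=O)CC(=O)CC(=O)Cc2cc(OC)ccc2Br)cc1 | intermediate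
7 | 2-(2-bromo-5-methoxybenzyl)-6-(4-methoxyphenyl)-4H-pyran-4-one | COc1ccc(-c2cc(=O)cc(Cc3cc(OC)ccc3Br)o2)cc1 | intermediate
8 | bis(2,4,6-trichlorophenyl) malonate | O=C(CC(=O)Oc1c(Cl)cc(Cl)cc1Cl)Oc1c(Cl)cc(Cl)cc1Cl | starting material
9 | lithium 2-(2-bromo-5-methoxybenzylidene)-6-(4-methoxyphenyl)-2H-pyran-4-olate (exocyclic C=C geometry mobile) | [Li+].COc1ccc(C2=CC([O-])=CC(=Cc3cc(OC)ccc3Br)O2)cc1 | intermediate
10 | lithium enolate of bis(2,4,6-trichlorophenyl) malonate | [Li+].[O-]C(Oc1c(Cl)cc(Cl)cc1Cl)=CC(=O)Oc1c(Cl)cc(Cl)cc1Cl | intermediate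
11 | 2,4,6-trichlorophenyl 3-oxoprop-2-enoate | O=C=CC(=O)Oc1c(Cl)cc(Cl)cc1Cl | intermediate
12 | 2,4,6-trichlorophenyl 4-(2-bromo-5-methoxyphenyl)-4-[6-(4-methoxyphenyl)-4-oxo-4H-pyran-2-yl]-3-oxobutanoate (racemic, labile centre) | COc1ccc(-c2cc(=O)cc(C(c3cc(OC)ccc3Br)C(=O)CC(=O)Oc3c(Cl)cc(Cl)cc3Cl)o2)cc1 | intermediate
13 | 4-(2-bromo-5-methoxyphenyl)-3-hydroxy-4-[6-(4-methoxyphenyl)-4-oxo-4H-pyran-2-yl]buta-1,3-dien-1-one (pyranyl and ketenyl groups cis) | COc1ccc(-c2cc(=O)cc(/C(c3cc(OC)ccc3Br)=C(O)\C=C=O)o2)cc1 | intermediate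
14 | 8-(2-bromo-5-methoxyphenyl)-5,7-dihydroxy-2-(4-methoxyphenyl)-4H-chromen-4-one | COc1ccc(-c2cc(=O)c3c(O)cc(O)c(-c4cc(OC)ccc4Br)c3o2)cc1 | intermediate
15 | 5,7-bis(benzyloxy)-8-(2-bromo-5-methoxyphenyl)-2-(4-methoxyphenyl)-4H-chromen-4-one | COc1ccc(-c2cc(=O)c3c(OCc4ccccc4)cc(OCc4ccccc4)c(-c4cc(OC)ccc4Br)c3o2)cc1 | intermediate
16 | 1-[2,4-bis(benzyloxy)-6-hydroxyphenyl]ethan-1-one | CC(=O)c1c(O)cc(OCc2ccccc2)cc1OCc1ccccc1 | starting material
17 | 2-acetyl-3,5-bis(benzyloxy)phenyl 2-[5,7-bis(benzyloxy)-2-(4-methoxyphenyl)-4-oxo-4H-chromen-8-yl]-4-methoxybenzoate | COc1ccc(-c2cc(=O)c3c(OCc4ccccc4)cc(OCc4ccccc4)c(-c4cc(OC)ccc4C(=O)Oc4cc(OCc5ccccc5)cc(OCc5ccccc5)c4C(C)=O)c3o2)cc1 | intermediate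
18 | 1-[2,4-bis(benzyloxy)-6-hydroxyphenyl]-3-{2-[5,7-bis(benzyloxy)-2-(4-methoxyphenyl)-4-oxo-4H-chromen-8-yl]-4-methoxyphenyl}propane-1,3-dione | COc1ccc(-c2cc(=O)c3c(OCc4ccccc4)cc(OCc4ccccc4)c(-c4cc(OC)ccc4C(=O)CC(=O)c4c(O)cc(OCc5ccccc5)cc4OCc4ccccc4)c3o2)cc1 | intermediate
19 | 5,7-bis(benzyloxy)-8-{2-[5,7-bis(benzyloxy)-4-oxo-4H-chromen-2-yl]-5-methoxyphenyl}-2-(4-methoxyphenyl)-4H-chromen-4-one | COc1ccc(-c2cc(=O)c3c(OCc4ccccc4)cc(OCc4ccccc4)c(-c4cc(OC)ccc4-c4cc(=O)c5c(OCc6ccccc6)cc(OCc6ccccc6)cc5o4)c3o2)cc1 | intermediate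
20 | 8-[2-(5,7-dihydroxy-4-oxo-4H-chromen-2-yl)-5-methoxyphenyl]-5,7-dihydroxy-2-(4-methoxyphenyl)-4H-chromen-4-one | COc1ccc(-c2cc(=O)c3c(O)cc(O)c(-c4cc(OC)ccc4-c4cc(=O)c5c(O)cc(O)cc5o4)c3o2)cc1 | target

Total step count: 7
Longest linear sequence: 7 steps (1 → 3 → 6 → 7 → 14 → 15 → 19 → 20)

Steps most likely to fail

1. Step 4 (the labelled step).
- Risk: proton shuffling between the two enolates without C–C bond formation; self-condensation of the ketene; opening of the pyranone by aryloxide or amide; or arrest after the first acylation.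
- Fallback with known chemistry, from 16 back to 15. Iodination of 16 ortho to the free phenol (NIS, cat. CF3CO2H, MeCN) should give 1-[4,6-bis(benzyloxy)-2-hydroxy-3-iodophenyl]ethan-1-one F1. Claisen–Schmidt condensation with 4-methoxybenzaldehyde (KOH, EtOH) leads to (E)-1-[4,6-bis(benzyloxy)-2-hydroxy-3-iodophenyl]-3-(4-methoxyphenyl)prop-2-en-1-one F2. Oxidative cyclisation (cat. I2, DMSO, 120 °C) leads to 5,7-bis(benzyloxy)-8-iodo-2-(4-methoxyphenyl)-4H-chromen-4-one F3. Suzuki–Miyaura coupling with (2-bromo-5-methoxyphenyl)boronic acid (Pd(PPh3)4, Na2CO3, DME–H2O, 80 °C), selective for C–I over C–Br, returns to 15. The price is that 3- versus 5-iodination has to be proved, which the main route avoids.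

2. Step 6.
- Risk: slow oxidative addition of the hindered, electron-rich bromide to zerovalent palladium under CO pressure; hydrodebromination; or arrest at the ester or diketone stage.
- Fallback from 15 back to 19. It moves the CO step onto an aryl iodide. Sonogashira coupling of 15 with trimethylsilylacetylene (PdCl2(PhCN)2, P(t-Bu)3, CuI, iPr2NH, dioxane, 50 °C) should give 5,7-bis(benzyloxy)-8-{5-methoxy-2-[(trimethylsilyl)ethynyl]phenyl}-2-(4-methoxyphenyl)-4H-chromen-4-one F4. K2CO3 in MeOH–THF frees 5,7-bis(benzyloxy)-8-(2-ethynyl-5-methoxyphenyl)-2-(4-methoxyphenyl)-4H-chromen-4-one F5. Purchased 3,5-bis(benzyloxy)phenol is iodinated (NIS, CH2Cl2, 0 °C) at the less hindered position next to the hydroxyl to 3,5-bis(benzyloxy)-2-iodophenol F6. F5, F6 and CO (1 atm) with PdCl2(dppf) in Et2NH at 60 °C undergo carbonylative Sonogashira coupling to 1-[2,4-bis(benzyloxy)-6-hydroxyphenyl]-3-{2-[5,7-bis(benzyloxy)-2-(4-methoxyphenyl)-4-oxo-4H-chromen-8-yl]-4-methoxyphenyl}prop-2-yn-1-one F7. F7 closes in the same flask to 19, the secondary amine favouring the six-membered over the five-membered ring.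

3. Step 2.
- Risk: proton transfer from the benzylic CH2 of 3 to the dianion in place of addition, so that conversion stalls.
- Fallback from 4 and 1 back to 6, without any strong base in the bond-forming event. Compound 4 is silylated twice (Me3SiOTf, Et3N, Et2O, 0 °C) to (Z)-1-(4-methoxyphenyl)-1,3-bis(trimethylsilyloxy)buta-1,3-diene F8. Acid 1 is converted ((COCl)2, cat. DMF, CH2Cl2) into 2-(2-bromo-5-methoxyphenyl)acetyl chloride F9. Mukaiyama-type C-acylation of the terminal carbon of F8 by F9 (CH2Cl2, −78 → 20 °C), followed by aqueous acid, returns to 6.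

Further compounds
F1 | step 4 | 1-[4,6-bis(benzyloxy)-2-hydroxy-3-iodophenyl]ethan-1-one | CC(=O)c1c(O)c(I)c(OCc2ccccc2)cc1OCc1ccccc1
F2 | step 4 | (E)-1-[4,6-bis(benzyloxy)-2-hydroxy-3-iodophenyl]-3-(4-methoxyphenyl)prop-2-en-1-one | COc1ccc(/C=C/C(=O)c2c(O)c(I)c(OCc3ccccc3)cc2OCc2ccccc2)cc1
F3 | step 4 | 5,7-bis(benzyloxy)-8-iodo-2-(4-methoxyphenyl)-4H-chromen-4-one | COc1ccc(-c2cc(=O)c3c(OCc4ccccc4)cc(OCc4ccccc4)c(I)c3o2)cc1
F4 | step 6 | 5,7-bis(benzyloxy)-8-{5-methoxy-2-[(trimethylsilyl)ethynyl]phenyl}-2-(4-methoxyphenyl)-4H-chromen-4-one | COc1ccc(-c2cc(=O)c3c(OCc4ccccc4)cc(OCc4ccccc4)c(-c4cc(OC)ccc4C#C[Si](C)(C)C)c3o2)cc1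
F5 | step 6 | 5,7-bis(benzyloxy)-8-(2-ethynyl-5-methoxyphenyl)-2-(4-methoxyphenyl)-4H-chromen-4-one | COc1ccc(-c2cc(=O)c3c(OCc4ccccc4)cc(OCc4ccccc4)c(-c4cc(OC)ccc4C#C)c3o2)cc1
F6 | step 6 | 3,5-bis(benzyloxy)-2-iodophenol | Oc1cc(OCc2ccccc2)cc(OCc2ccccc2)c1I
F7 | step 6 | 1-[2,4-bis(benzyloxy)-6-hydroxyphenyl]-3-{2-[5,7-bis(benzyloxy)-2-(4-methoxyphenyl)-4-oxo-4H-chromen-8-yl]-4-methoxyphenyl}prop-2-yn-1-one | COc1ccc(-c2cc(=O)c3c(OCc4ccccc4)cc(OCc4ccccc4)c(-c4cc(OC)ccc4C#CC(=O)c4c(O)cc(OCc5ccccc5)cc4OCc4ccccc4)c3o2)cc1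
F8 | step 2 | (Z)-1-(4-methoxyphenyl)-1,3-bis(trimethylsilyloxy)buta-1,3-diene | COc1ccc(/C(O[Si](C)(C)C)=C/C(=C)O[Si](C)(C)C)cc1
F9 | step 2 | 2-(2-bromo-5-methoxyphenyl)acetyl chloride | COc1ccc(Br)c(CC(=O)Cl)c1
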